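- The overall equation turns one starting material into one product, so starting material left plus product stays at the charge as long as no other path takes any; the reckoning below assumes that.

| flask | starting material | reagent | free catalyst | time |
|---|---|---|---|---|
| dawn | 120 mM | 360 mM | 12.0 mM |  |
| summer | 48.0 mM | 288 mM | 12.0 mM |  |
| autumn | 120 mM | 360 mM | 18.0 mM |  |
| dusk | 240 mM | 360 mM | 12.0 mM |  |
| spring | 780 mM | 360 mM | 12.0 mM | 14 min |

| run | time / min | [product] / mM |
|---|---|---|
| dawn run | 1.8 | 9.0 |
| dawn run | 3.5 | 18.5 |
| dawn run | 5.2 | 25.6 |
| dawn run | 7.0 | 31.1 |
| dawn run | 8.8 | 35.9 |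
| dawn run | 10 | 38.9 |
| dawn run | 12 | 41.8 |
| dawn run | 14 | 44.7 |
| summer run | 1.8 | 4.1 |
| summer run | 3.5 | 7.5 |
| summer run | 5.2 | 11.1 |
| summer run | 7.0 | 13.9 |
| summer run | 8.8 | 15.7 |
| summer run | 10 | 16.8 |
| summer run | 12 | 18.1 |
| summer run | 14 | 19.0 |
| autumn run | 1.8 | 13.4 |
| autumn run | 3.5 | 25.4 |
| autumn run | 5.2 | 34.3 |
| autumn run | 7.0 | 42.3 |
| autumn run | 8.8 | 48.4 |
| autumn run | 10 | 50.0 |
| autumn run | 12 | 53.8 |
| autumn run | 14 | 56.8 |
| dusk run | 1.8 | 14.7 |
| dusk run | 3.5 | 28.1 |
| dusk run | 5.2 | 40.3 |
| dusk run | 7.0 | 51.3 |
| dusk run | 8.8 | 59.6 |
| dusk run | 10 | 65.0 |
| dusk run | 12 | 72.7 |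
| dusk run | 14 | 77.9 |

(scatter of a reading: 0.4 mM)

- Overall: starting material + reagent -> product, with free catalyst as catalyst.
- Constant volume, constant temperature.
- A reading of a species includes what of it is bound.
- An order is taken over about fifteen percent of the charge, up and down.

* apparent order in [starting material] of the starting rate, round the charge of the dawn run (the rate where two percent of its starting material have turned into product) (one fixed amount of product, the same in the runs compared)
* apparent order in [reagent] of the starting rate, round the charge of the dawn run (the rate where two percent of its starting material have turned into product)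
* product in the spring run at 14 min, as a share of the starting material charged

- The dawn run reads 18.5 mM of product at 3.5 min, an early rate of 5.29 mM min⁻¹; held steady, that rate gives 74.1 mM by 14 min, yet the reading there is 44.7 mM.
- The dawn run therefore keeps 0.604, and this ratio of product made to what the early rate would have made held steady is the keep share.
- The dusk run, read the same way, has an early rate of 8.03 mM min⁻¹ and a keep share of 0.693.
- Doubling the starting material from dawn to dusk multiplies the early rate by 1.52, less than 2, so my reckoning takes the rate as proportional to a fill fraction: starting material over starting material plus a bend charge (an apparent Michaelis constant).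
- These two readings put the bend charge at 259 mM, and the order in starting material round the dawn charge is then 0.683.
- The summer run, with an early rate of 2.14 mM min⁻¹, leaves after the fill fraction a reagent order near 0.884, a loose value resting on the single reading of 7.5 mM at 3.5 min.
- The spring run shares its reagent and free catalyst with the dusk run, so the fill fraction carries the dusk rate to 12.5 mM min⁻¹, and the dusk keep share gives a first answer of 122 mM.
- Going round once more, that first answer leaves the spring fill fraction at 0.956 of its start, against 0.800 in the dusk run.
- Averaging each with its start raises the spring keep share to 0.753, which gives 132 mM, or 16.9 % of the charge.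
- The forecast, which says “the loss looks mainly like catalyst dying”, gives 0.72 (0.6 to 0.85) in starting material, 0.45 (0.1 to 0.9) in reagent, and 18 % (13.5 % to 22 %) for the spring run; it differs from my reckoning on each.
- Round the dawn charge, the starting rate has apparent orders of 0.60 in starting material and 0.47 in reagent; the spring run gives 18.0 % of its starting material as product at 14 min, while the fit on the main steps gave 24.2 % for that run.

    free catalyst + starting material → catalyst-substrate complex (8.340 M⁻¹ min⁻¹)
    catalyst-substrate complex + reagent → product + free catalyst (4.170 M⁻¹ min⁻¹)
    starting material → decomposed substrate (0.07080 min⁻¹)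
    2 free catalyst → 2 spent catalyst (3.996 M⁻¹ min⁻¹)

- That share is 141 mM of product, a keep share of 0.806 on the reckoned spring rate, higher than the dawn run's 0.604. On the autumn run's simulated rate of 7.3 mM min⁻¹, the dawn keep share gives 61.7 mM by 14 min, more than the autumn reading of 56.8 mM.

(The earlier runs and the new flask stem from a simulated flask on assumed constants; scatter was added.)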